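Assumption: bicyclic compounds carry labdane numbering (C1–C10 ring carbons, C11–C16 side chain, C17 on C8, C18/C19 on C4, C20 on C10); α is the face of CH3-20 in the target, which is (5R,8S,9R,10S,13E); 4-hydroxybut-2-ynoic acid is taken as a catalogue compound.

**Retrosynthetic overview**

1. Target ⇒ O-acetylation of the 16-hydroxy acid; the C17 aldehyde comes from a methyl ester, with C8 set by equilibration; the side chain comes from a C12–C13 Negishi coupling with a (Z)-β-iodo acid.
2. The Δ6 olefin and H-8 ⇒ deconjugation of a Δ7 enoate.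
3. Key disconnection C9–C10: a tertiary C10 radical (metal-hydride H-atom transfer, MHAT) closes ring B by 6-endo addition to the (Z)-enoate of a Baylis–Hillman-type acetate and then expels acetate; C5 controls C10 and C9.
4. Cyclisation substrate ⇒ ring-A aldehyde + bromo ynoate (hydroalumination/aldol).
5. Ring A is made first (Robinson annulation, CBS reduction, Claisen transfer of chirality to C5); ring B second (radical step).

**Route**

Step 1
Reactants: 1 2-methylpropanal; 2 pent-1-en-3-one
Product: 4 2,4,4-trimethylcyclohex-2-en-1-one, via keto aldehyde 3 (not isolated)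
Conditions: H2SO4 (cat.), PhMe, reflux, Dean–Stark
Reagents that add atoms: none
Why: acid-catalysed Robinson annulation (Michael addition of the aldehyde enol to the enone, then aldol condensation of the ethyl-ketone CH2 onto CHO); no stereocentre is formed.

Step 2
Reactants: 4 2,4,4-trimethylcyclohex-2-en-1-one
Product: 5 (1S)-2,4,4-trimethylcyclohex-2-en-1-ol
Conditions: (R)-Me-CBS (10 mol %), BH3·SMe2 (0.7 equiv), THF, −20 °C; MeOH
Reagents that add atoms: none
Why: Corey–Bakshi–Shibata reduction; the α-methylalkenyl arm acts as the large group, so the (R)-oxazaborolidine gives the (S)-carbinol by 1,2-reduction.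

Step 3
Reactants: 5 (1S)-2,4,4-trimethylcyclohex-2-en-1-ol
Product: 7 [(1R)-2,6,6-trimethylcyclohex-2-en-1-yl]acetaldehyde, via allyl vinyl ether 6 (not isolated)
Conditions: ethyl vinyl ether, Hg(OAc)2 (10 mol %), reflux; evaporate; PhMe, 190 °C, sealed tube
Reagents that add atoms: ethyl vinyl ether, C=COCC
Why: Hg(II) transvinylation then Claisen [3,3] rearrangement; it is suprafacial, so the new C–C bond forms on the ring face that held C–O, which sets the future C5 as R and moves the olefin to C1=C10.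

Step 4
Reactants: 8 4-bromobut-1-yne
Product: 10 methyl 5-bromopent-2-ynoate, via lithium acetylide 9 (not isolated)
Conditions: LDA (1.0 equiv), THF, −78 °C; ClCO2Me (1.2 equiv), −78 → −20 °C
Reagents that add atoms: methyl chloroformate, COC(=O)Cl
Why: C-acylation of the lithium acetylide; the cold, base-limited protocol avoids HBr loss from the product.

Step 5
Reactants: 10 methyl 5-bromopent-2-ynoate; 7 [(1R)-2,6,6-trimethylcyclohex-2-en-1-yl]acetaldehyde
Product: 13 methyl (2Z)-2-{1-acetoxy-2-[(1R)-2,6,6-trimethylcyclohex-2-en-1-yl]ethyl}-5-bromopent-2-enoate (both epimers at the acetoxy carbon), via vinylalane 11 (not isolated), via aluminium alkoxide 12 (not isolated)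
Conditions: DIBAL-H (1.05 equiv), HMPA (2 equiv), THF, 0 °C; 10, 0 °C, 1 h; 7 (0.9 equiv), 0 °C; Ac2O, pyridine, 0 → 23 °C
Reagents that add atoms: acetic anhydride, CC(=O)OC(C)=O
Why: conjugate hydroalumination of the ynoate (H and Al syn) gives the α-aluminio enoate, whose aldol addition to 7 occurs anti to the β-substituent (vinylalumination, a Morita–Baylis–Hillman surrogate), so CH2CH2Br stays cis to CO2Me (Z); the alkoxide is acetylated in the flask, and the uncontrolled carbinol centre is erased in step 6.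

Step 6
Reactants: 13 methyl (2Z)-2-{1-acetoxy-2-[(1R)-2,6,6-trimethylcyclohex-2-en-1-yl]ethyl}-5-bromopent-2-enoate
Product: 15 methyl (5R,9S,10R)-12-bromo-13,14,15,16-tetranorlabd-7-en-17-oate (H-5β/H-9β/CH3-20α), via β-acetoxy ester 14 (not isolated)
Conditions: Fe(acac)3 (30 mol %), PhSiH3 (2.5 equiv), EtOH/(CH2OH)2 5:1, 60 °C; then DBU (1.5 equiv), 0 °C
Reagents that add atoms: none
Why: Proposed new method: Fe–H transfers H• to C1 of the trisubstituted ring olefin, and the tertiary C10 radical closes ring B by 6-endo Giese addition to C9 of the (Z)-enoate through a chair transition state (C5 chain equatorial gives the trans ring fusion with CH3-20 α; C11, trans to C7 on the olefin, becomes equatorial, α); the α-ester radical is reduced to the iron enolate, which expels acetate (E1cB, completed by DBU); the closest known reactions are Fe(acac)3/PhSiH3 reductive olefin coupling, MHAT radical polyene cyclisations ending on unsaturated esters (which pass through the same C10 radical), and radical SN2′ allylations with Baylis–Hillman acetates.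

Step 7
Reactants: 15 methyl (5R,9S,10R)-12-bromo-13,14,15,16-tetranorlabd-7-en-17-oate
Product: 17 methyl (5R,8R,9R,10S)-12-bromo-13,14,15,16-tetranorlabd-6-en-17-oate (CO2Me-8α), via lithium dienolate 16 (not isolated)
Conditions: LDA (1.2 equiv), THF, −78 °C, 30 min; cannulate into AcOH/THF, −78 °C
Reagents that add atoms: none
Why: kinetic γ-deprotonation at C6 and irreversible α-protonation (deconjugation); the proton enters C8 from the β face, away from axial CH3-20 and the C9 chain, so the ester is 8α here (any 8β ester converges in step 10).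

Step 8
Reactants: 18 4-hydroxybut-2-ynoic acid
Product: 19 (2Z)-4-hydroxy-3-iodobut-2-enoic acid
Conditions: NaI (1.5 equiv), AcOH (2 equiv), MeCN, 70 °C
Reagents that add atoms: sodium iodide, [Na+].[I-]
Why: hydroiodination of an alkynoic acid by iodide conjugate addition and anti protonation gives the Z isomer (I cis to CO2H); any E isomer lactonises and is removed by bicarbonate extraction.

Step 9
Reactants: 17 methyl (5R,8R,9R,10S)-12-bromo-13,14,15,16-tetranorlabd-6-en-17-oate; 19 (2Z)-4-hydroxy-3-iodobut-2-enoic acid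
Product: 23 (5R,8R,9R,10S,13E)-16-hydroxylabda-6,13-diene-15,17-dioic acid 17-methyl ester (CO2Me-8α), via bis-silyl iodo acid 20 (not isolated), via alkylzinc bromide 21 (not isolated), via bis-silyl coupling product 22 (not isolated)
Conditions: 19, BSA (1.1 equiv), THF, 23 °C; 17, Zn (LiCl, TMSCl-activated), THF, 45 °C; combine, Pd(dppf)Cl2 (5 mol %), 40 °C; aq. citric acid
Reagents that add atoms: none
Why: Negishi sp3–sp2 cross-coupling retains the alkene geometry, so the new C12–C13 bond is cis to CO2H (13E); transient O-silylation masks OH and CO2H from the organozinc and is lost on work-up.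

Step 10
Reactants: 23 (5R,8R,9R,10S,13E)-16-hydroxylabda-6,13-diene-15,17-dioic acid 17-methyl ester
Product: 25 (5R,8S,9R,10S,13E)-16-hydroxy-17-oxolabda-6,13-dien-15-oic acid, via 8-epi aldehyde 24 (not isolated)
Conditions: DIBAL-H (3.5 equiv), CH2Cl2, −78 °C; Rochelle salt; crude + DBU (1.2 equiv), CH2Cl2, 0 °C; pH 4 buffer
Reagents that add atoms: none
Why: DIBAL-H turns OH and CO2H into aluminates that are inert at −78 °C and reduces the methyl ester to the aldehyde (partial ester reduction); DBU then equilibrates C8 through the dienolate, whose kinetic α-reprotonation funnels material to the more stable 8β aldehyde (pseudo-equatorial, trans to the C9 chain, no 1,3-diaxial CHO/CH3-20 contact).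

Step 11
Reactants: 25 (5R,8S,9R,10S,13E)-16-hydroxy-17-oxolabda-6,13-dien-15-oic acid
Product: 26 (5R,8S,9R,10S,13E)-16-acetoxy-17-oxolabda-6,13-dien-15-oic acid (target)
Conditions: vinyl acetate (5 equiv), Novozym 435 (CAL-B), MTBE, 30 °C
Reagents that add atoms: vinyl acetate, CC(=O)OC=C
Why: lipase-catalysed transesterification acetylates only the primary allylic alcohol at neutral pH, so CO2H, CHO and the base-labile C8 centre are untouched.

**Compound list**

1 | 2-methylpropanal | CC(C)C=O | starting material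
2 | pent-1-en-3-one | C=CC(=O)CC | starting material
3 | 2,2-dimethyl-5-oxoheptanal | CCC(=O)CCC(C)(C)C=O | intermediate
4 | 2,4,4-trimethylcyclohex-2-en-1-one | CC1=CC(C)(C)CCC1=O | intermediate
5 | (1S)-2,4,4-trimethylcyclohex-2-en-1-ol | O[C@H]1CCC(C)(C)C=C1C | intermediate
6 | (6S)-6-(ethenyloxy)-1,3,3-trimethylcyclohex-1-ene | C=CO[C@H]1CCC(C)(C)C=C1C | intermediate
7 | [(1R)-2,6,6-trimethylcyclohex-2-en-1-yl]acetaldehyde | O=CC[C@@H]1C(C)(C)CCC=C1C | intermediate
8 | 4-bromobut-1-yne | C#CCCBr | starting material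
9 | lithium 4-bromobut-1-yn-1-ide | [Li]C#CCCBr | intermediate
10 | methyl 5-bromopent-2-ynoate | COC(=O)C#CCCBr | intermediate
11 | methyl (2E)-5-bromo-2-(diisobutylalumanyl)pent-2-enoate | BrCC/C=C(\C(=O)OC)[Al](CC(C)C)CC(C)C | intermediate
12 | diisobutylaluminium alkoxide of methyl (2Z)-5-bromo-2-{1-hydroxy-2-[(1R)-2,6,6-trimethylcyclohex-2-en-1-yl]ethyl}pent-2-enoate (both carbinol epimers) | BrCC/C=C(\C(=O)OC)C(O[Al](CC(C)C)CC(C)C)C[C@@H]1C(C)(C)CCC=C1C | intermediate
13 | methyl (2Z)-2-{1-acetoxy-2-[(1R)-2,6,6-trimethylcyclohex-2-en-1-yl]ethyl}-5-bromopent-2-enoate (both epimers at the acetoxy carbon) | BrCC/C=C(\C(=O)OC)C(OC(C)=O)C[C@@H]1C(C)(C)CCC=C1C | intermediate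
14 | methyl (5R,9R,10S)-7-acetoxy-12-bromo-13,14,15,16-tetranorlabdan-17-oate (mixture at C7 and C8) | BrCC[C@@H]1C(C(=O)OC)C(OC(C)=O)C[C@@H]2C(C)(C)CCC[C@@]12C | intermediate
15 | methyl (5R,9S,10R)-12-bromo-13,14,15,16-tetranorlabd-7-en-17-oate (H-5β, H-9β, CH3-20α) | BrCC[C@@H]1C(C(=O)OC)=CC[C@@H]2C(C)(C)CCC[C@@]12C | intermediate
16 | lithium dienolate of 15 (C6=C7 and C8=C17(OMe)OLi) | BrCC[C@@H]1C(=C(OC)O[Li])C=C[C@@H]2C(C)(C)CCC[C@@]12C | intermediate
17 | methyl (5R,8R,9R,10S)-12-bromo-13,14,15,16-tetranorlabd-6-en-17-oate (CO2Me-8α) | BrCC[C@@H]1[C@H](C(=O)OC)C=C[C@@H]2C(C)(C)CCC[C@@]12C | intermediate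
18 | 4-hydroxybut-2-ynoic acid | OCC#CC(=O)O | starting material
19 | (2Z)-4-hydroxy-3-iodobut-2-enoic acid | OC/C(I)=C/C(=O)O | intermediate
20 | trimethylsilyl (2Z)-3-iodo-4-(trimethylsilyloxy)but-2-enoate | C[Si](C)(C)OC/C(I)=C/C(=O)O[Si](C)(C)C | intermediate
21 | [(5R,8R,9R,10S)-17-methoxy-17-oxo-13,14,15,16-tetranorlabd-6-en-12-yl]zinc bromide | Br[Zn]CC[C@@H]1[C@H](C(=O)OC)C=C[C@@H]2C(C)(C)CCC[C@@]12C | intermediate
22 | trimethylsilyl ester and trimethylsilyl ether of 23 | C[Si](C)(C)OC/C(=C/C(=O)O[Si](C)(C)C)CC[C@@H]1[C@H](C(=O)OC)C=C[C@@H]2C(C)(C)CCC[C@@]12C | intermediate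
23 | (5R,8R,9R,10S,13E)-16-hydroxylabda-6,13-diene-15,17-dioic acid 17-methyl ester (CO2Me-8α) | OC/C(=C/C(=O)O)CC[C@@H]1[C@H](C(=O)OC)C=C[C@@H]2C(C)(C)CCC[C@@]12C | intermediate
24 | (5R,8R,9R,10S,13E)-16-hydroxy-17-oxolabda-6,13-dien-15-oic acid (CHO-8α) | OC/C(=C/C(=O)O)CC[C@@H]1[C@H](C=O)C=C[C@@H]2C(C)(C)CCC[C@@]12C | intermediate
25 | (5R,8S,9R,10S,13E)-16-hydroxy-17-oxolabda-6,13-dien-15-oic acid (CHO-8β) | OC/C(=C/C(=O)O)CC[C@@H]1[C@@H](C=O)C=C[C@@H]2C(C)(C)CCC[C@@]12C | intermediate
26 | (5R,8S,9R,10S,13E)-16-acetoxy-17-oxolabda-6,13-dien-15-oic acid (H-5β, H-9β, CH3-20α, CHO-8β) | CC(=O)OC/C(=C/C(=O)O)CC[C@@H]1[C@@H](C=O)C=C[C@@H]2C(C)(C)CCC[C@@]12C | target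

**Step count**

Total: 11 steps. Longest linear sequence: 9 steps (1, 2, 3, 5, 6, 7, 9, 10, 11).

**Steps most likely to fail**

Step 6 (radical ring closure). The iron hydride may reduce the enoate or quench the C10 radical before it cyclises, and some cis-fused or 9-epi material is possible. The fallback sets out from 13 and returns at 15. Mukaiyama hydration of the ring olefin (Co(acac)2, PhSiH3, O2, i-PrOH) gives the tertiary alcohol F1. Oxalyl chloride, then N-hydroxyphthalimide/Et3N, gives the tert-alkyl N-phthalimidoyl oxalate F2. Visible-light reduction (Ru(bpy)3(PF6)2, Hantzsch ester, i-Pr2NEt·HBF4, blue LEDs) releases the same C10 radical by double decarboxylation in a medium free of metal hydride. Cyclisation and H-transfer give 14, and DBU returns the route to 15.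

Step 10 (partial reduction on a hydroxy acid, then C8 equilibration). Over-reduction is possible, and the dienolate can leak to the conjugated Δ7 enal. The fallback sets out from 17 and returns at 25; it reduces and equilibrates before the side chain is present. DIBAL-H on 17 (−78 °C) gives the 8α bromo aldehyde F6, which DBU equilibrates to the 8β bromo aldehyde F7. HC(OMe)3/PPTS/MeOH gives the dimethyl acetal F8. Zn/LiCl gives the alkylzinc F9, and Pd-catalysed Negishi coupling with 20 gives the silylated acetal F10. 1 M HCl/THF removes the silyl groups and the acetal to give 25.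

Step 5 (hydroalumination/aldol). The Z selectivity, hydride attack on the bromide, and isomerisation of the allylic acetate are uncertain. The fallback sets out from 10 and 7 and returns at 13. Pd(PPh3)4-catalysed syn-hydrostannation of 10 (Bu3SnH) gives the α-stannyl enoate F3. I2 gives the α-iodo enoate F4 with retention. Nozaki–Hiyama–Kishi addition to 7 (CrCl2, cat. NiCl2, DMSO) gives the allylic alcohol F5 with CH2CH2Br cis to CO2Me. Ac2O/pyridine gives 13.

**Further compounds**

F1 | step 6 | methyl (2Z)-2-{1-acetoxy-2-[(1R)-2-hydroxy-2,6,6-trimethylcyclohexyl]ethyl}-5-bromopent-2-enoate (mixture at the carbinol and acetoxy carbons) | BrCC/C=C(\C(=O)OC)C(OC(C)=O)C[C@@H]1C(C)(C)CCCC1(C)O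
F2 | step 6 | N-phthalimidoyl oxalate of F1 | BrCC/C=C(\C(=O)OC)C(OC(C)=O)C[C@@H]1C(C)(C)CCCC1(C)OC(=O)C(=O)ON1C(=O)c2ccccc2C1=O
F3 | step 5 | methyl (2E)-5-bromo-2-(tributylstannyl)pent-2-enoate | BrCC/C=C(\C(=O)OC)[Sn](CCCC)(CCCC)CCCC
F4 | step 5 | methyl (2E)-5-bromo-2-iodopent-2-enoate | BrCC/C=C(\C(=O)OC)I
F5 | step 5 | methyl (2Z)-5-bromo-2-{1-hydroxy-2-[(1R)-2,6,6-trimethylcyclohex-2-en-1-yl]ethyl}pent-2-enoate (both carbinol epimers) | BrCC/C=C(\C(=O)OC)C(O)C[C@@H]1C(C)(C)CCC=C1C
F6 | step 10 | (5R,8R,9R,10S)-12-bromo-13,14,15,16-tetranorlabd-6-en-17-al (CHO-8α) | BrCC[C@@H]1[C@H](C=O)C=C[C@@H]2C(C)(C)CCC[C@@]12C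
F7 | step 10 | (5R,8S,9R,10S)-12-bromo-13,14,15,16-tetranorlabd-6-en-17-al (CHO-8β) | BrCC[C@@H]1[C@@H](C=O)C=C[C@@H]2C(C)(C)CCC[C@@]12C
F8 | step 10 | (5R,8S,9R,10S)-12-bromo-17,17-dimethoxy-13,14,15,16-tetranorlabd-6-ene | BrCC[C@@H]1[C@@H](C(OC)OC)C=C[C@@H]2C(C)(C)CCC[C@@]12C
F9 | step 10 | [(5R,8S,9R,10S)-17,17-dimethoxy-13,14,15,16-tetranorlabd-6-en-12-yl]zinc bromide | Br[Zn]CC[C@@H]1[C@@H](C(OC)OC)C=C[C@@H]2C(C)(C)CCC[C@@]12C
F10 | step 10 | trimethylsilyl (5R,8S,9R,10S,13E)-17,17-dimethoxy-16-(trimethylsilyloxy)labda-6,13-dien-15-oate | C[Si](C)(C)OC/C(=C/C(=O)O[Si](C)(C)C)CC[C@@H]1[C@@H](C(OC)OC)C=C[C@@H]2C(C)(C)CCC[C@@]12C
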